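**Retrosynthetic overview**

1. Rings A and B are bought ready-made, ring A in 2',6'-dihydroxy-4'-methoxyacetophenone 1 and ring B in benzaldehyde 2; only ring C is built.
2. Enone C=C disconnection (crossed aldol, through aldol adduct 3) leads to the symmetrical chalcone 4; its two ortho-hydroxyls are equivalent, so ring closure has no regiochemical choice.
3. O1–C2 disconnection: ring C closes by a catalytic enantioselective 6-endo oxa-Michael addition of 4 (a small-molecule stand-in for chalcone isomerase), setting C2 and giving (2S)-pinostrobin 5.
4. C6–C1'' disconnection: geraniol 6 is attached last, ortho to the only free phenol of 5, as the aromatic prenyltransferase does on the finished flavanone, giving target 7.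
5. No protecting groups; three steps in all.

Assumption: the facial sense of the cinchona thiourea is taken by analogy with activated chalcones (quinidine-derived catalyst gives 2S); should the first run give 2R, the quinine-derived pseudoenantiomer N-[3,5-bis(trifluoromethyl)phenyl]-N'-[(8α,9S)-6'-methoxycinchonan-9-yl]thiourea replaces it and nothing else changes.

**Route**

Step 1
Reactants: 1 2',6'-dihydroxy-4'-methoxyacetophenone; 2 benzaldehyde
Product: 4 (E)-2',6'-dihydroxy-4'-methoxychalcone (pinostrobin chalcone), via aldol adduct 3 (not isolated)
Conditions: 2 (1.5 equiv), KOH (50% aq, 15 equiv), EtOH, N2, 0 °C to rt, 48 h; then ice-cold 1 M HCl to pH 5, filter, recrystallise (MeOH/H2O) until free of flavanone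
Reagents that add atoms: none
Why: Claisen–Schmidt (crossed aldol) condensation: the methyl ketone enolate of 1 adds to non-enolisable 2, aldol 3 loses water by E1cB to the conjugated (E)-enone, the strongly basic medium holds the product as the ring-open chalcone phenolate, and a cold weakly acidic quench precipitates 4 before it can close; no lasting stereocentre is formed (3 is racemic and transient).

Step 2
Reactants: 4 (E)-2',6'-dihydroxy-4'-methoxychalcone
Product: 5 (2S)-pinostrobin [(2S)-5-hydroxy-7-methoxy-2-phenylchroman-4-one]
Conditions: N-[3,5-bis(trifluoromethyl)phenyl]-N'-[(9R)-6'-methoxycinchonan-9-yl]thiourea (quinidine-derived, 10 mol %), PhCl, −20 °C, 48–72 h; SiO2 plug; recrystallise (MeOH) to ≥99% ee (chiral HPLC)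
Reagents that add atoms: none
Why: Proposed new method: the quinuclidine nitrogen deprotonates one of the two equivalent, acidic ortho-phenols of 4 to a tight chiral ammonium phenoxide while the thiourea N–H pair binds the enone carbonyl (already polarised by the hydrogen bond from the other ortho-OH, the feature that makes such chalcones close easily in the plant), so the phenoxide adds 6-endo to one face of the enone and the catalyst-bound enol is protonated to give the (2S)-flavanone, which the 5-OH···O=C hydrogen bond makes thermodynamically favoured and which is configurationally stable at −20 °C; the closest known reaction type is the cinchona-thiourea- or quinine-catalysed enantioselective intramolecular oxa-Michael addition of 2'-hydroxychalcones (high ee with an extra α-ester activating group, moderate ee without) and of phloroglucinol-type ortho-hydroxyaryl enones.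

Step 3
Reactants: 5 (2S)-pinostrobin; 6 geraniol [(2E)-3,7-dimethylocta-2,6-dien-1-ol]
Product: 7 (2S)-6-geranylpinostrobin [(2S)-6-[(2E)-3,7-dimethylocta-2,6-dien-1-yl]-5-hydroxy-7-methoxy-2-phenylchroman-4-one]
Conditions: 6 (1.3 equiv), acidic Al2O3 (activated, ca. 2 g per mmol of 5), ClCH2CH2Cl, 60 °C, 16 h; filter, wash with EtOAc, chromatography
Reagents that add atoms: none
Why: Alumina-directed ortho-allylation of a phenol with an allylic alcohol (a surface-templated Friedel–Crafts alkylation): the 5-OH, the only free phenol of 5, anchors ring A to the acidic Al2O3 surface, geraniol ionised on a neighbouring site is captured through its primary carbon by C6, the only free ortho position, with the E-alkene kept, and the base-free conditions leave the C2 stereocentre from step 2 untouched.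

**Compound list**

1 | 2',6'-dihydroxy-4'-methoxyacetophenone [1-(2,6-dihydroxy-4-methoxyphenyl)ethan-1-one] | COc1cc(O)c(C(C)=O)c(O)c1 | starting material
2 | benzaldehyde | O=Cc1ccccc1 | starting material
3 | aldol adduct, 1-(2,6-dihydroxy-4-methoxyphenyl)-3-hydroxy-3-phenylpropan-1-one (racemic) | COc1cc(O)c(C(=O)CC(O)c2ccccc2)c(O)c1 | intermediate
4 | (E)-2',6'-dihydroxy-4'-methoxychalcone [(2E)-1-(2,6-dihydroxy-4-methoxyphenyl)-3-phenylprop-2-en-1-one] | COc1cc(O)c(C(=O)/C=C/c2ccccc2)c(O)c1 | intermediate
5 | (2S)-pinostrobin [(2S)-5-hydroxy-7-methoxy-2-phenylchroman-4-one] | COc1cc2c(c(O)c1)C(=O)C[C@@H](c1ccccc1)O2 | intermediate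
6 | geraniol [(2E)-3,7-dimethylocta-2,6-dien-1-ol] | CC(C)=CCC/C(C)=C/CO | starting material
7 | (2S)-6-geranylpinostrobin | COc1cc2c(c(O)c1C/C=C(\C)CCC=C(C)C)C(=O)C[C@@H](c1ccccc1)O2 | target

**Totals**

Total step count: 3. Longest linear sequence: 3 steps (1 → 4 → 5 → 7).

**Steps most likely to fail, with fallbacks**

Most at risk is step 2. The enone carries no extra activating group, the chalcone also closes without catalyst, and a slow retro-reaction can erode the ee, so the enantioselectivity may stay moderate. The fallback gives up asymmetric ring closure and instead sets C2 by asymmetric C–C bond formation on a preformed ring C. It sets out from 1: heating 1 with N,N-dimethylformamide dimethyl acetal gives the enaminone (2E)-1-(2,6-dihydroxy-4-methoxyphenyl)-3-(dimethylamino)prop-2-en-1-one F1. Brief treatment with aqueous HCl closes it, with loss of dimethylamine, to 5-hydroxy-7-methoxy-4H-chromen-4-one F2. Enantioselective conjugate addition of phenylboronic acid to F2 follows, with Pd(OCOCF3)2 and (R)-4-tert-butyl-2-(pyridin-2-yl)-4,5-dihydrooxazole, NH4PF6 and H2O in ClCH2CH2Cl at 60 °C. The ligand enantiomer is chosen by analogy with cyclic enones and is to be confirmed on the first run. This gives 5, where the fallback rejoins the route before step 3.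

Second is step 3. Possible failures are attack at C8 or double geranylation, chroman formation by the 5-OH adding to the new side chain, E/Z or allylic scrambling of the geranyl cation, and partial loss of ee at C2 on the warm oxide surface. The fallback fixes the position by halogen and joins the chain by cross-coupling under neutral conditions. It sets out from 5: iodination with benzyltrimethylammonium dichloroiodate (BnMe3N·ICl2) and CaCO3 in CH2Cl2/MeOH at rt goes ortho to the free 5-OH and gives (2S)-5-hydroxy-6-iodo-7-methoxy-2-phenylchroman-4-one F3. Stille coupling of F3 with tributyl[(2E)-3,7-dimethylocta-2,6-dien-1-yl]stannane F4 (made from commercial geranyl bromide and Bu3SnLi in THF at −78 °C) with Pd2(dba)3 and AsPh3 in DMF at 60 °C joins the primary carbon of the chain to C6. It returns to the route at 7.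

Third is step 1. The doubly deprotonated acetophenone enolises slowly, benzaldehyde is lost to Cannizzaro reaction, and part of 4 may close to racemic pinostrobin on work-up. Any racemic flavanone carried forward would lower the ee of step 2, which is why 4 is crystallised until free of it. The fallback masks the phenols so that the condensation is fast and closure is impossible until the chalcone is in hand. It sets out from 1: NaH and chloromethyl methyl ether in DMF at 0 °C give 1-[4-methoxy-2,6-bis(methoxymethoxy)phenyl]ethan-1-one F5. Claisen–Schmidt condensation of F5 with 2 (KOH, EtOH, rt) gives (2E)-1-[4-methoxy-2,6-bis(methoxymethoxy)phenyl]-3-phenylprop-2-en-1-one F6. Mild acetal cleavage of F6 (HCl, MeOH, rt) returns to the route at 4.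

**Further compounds**

F1 | step 2 | (2E)-1-(2,6-dihydroxy-4-methoxyphenyl)-3-(dimethylamino)prop-2-en-1-one | COc1cc(O)c(C(=O)/C=C/N(C)C)c(O)c1
F2 | step 2 | 5-hydroxy-7-methoxy-4H-chromen-4-one | COc1cc(O)c2c(c1)occc2=O
F3 | step 3 | (2S)-5-hydroxy-6-iodo-7-methoxy-2-phenylchroman-4-one | COc1cc2c(c(O)c1I)C(=O)C[C@@H](c1ccccc1)O2
F4 | step 3 | tributyl[(2E)-3,7-dimethylocta-2,6-dien-1-yl]stannane | CCCC[Sn](CCCC)(CCCC)C/C=C(\C)CCC=C(C)C
F5 | step 1 | 1-[4-methoxy-2,6-bis(methoxymethoxy)phenyl]ethan-1-one | COCOc1cc(OC)cc(OCOC)c1C(C)=O
F6 | step 1 | (2E)-1-[4-methoxy-2,6-bis(methoxymethoxy)phenyl]-3-phenylprop-2-en-1-one | COCOc1cc(OC)cc(OCOC)c1C(=O)/C=C/c1ccccc1
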